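**Retrosynthetic overview**
- The hydroperoxide and the tetrasubstituted alkene come last, from a singlet-oxygen ene reaction on a trisubstituted ring B alkene whose side-chain carbon carries the hydrogen to be abstracted.
- That alkene comes from a tetrasubstituted enone by reductive 1,3-transposition, and the enone from a tertiary allylic alcohol by oxidative 1,3-transposition.
- Key bond: the ethylene bridge carbon next to ring B is joined to the ring B ketone carbon. The left-half aldehyde carbon reacts as a carbanion (its N–H hydrazone under Ru catalysis), so two carbonyl carbons are coupled and N2 is the only by-product.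
- Left half: one cascade on a bis-epoxide builds the oxepane first, then the cyclohexane, then a γ-lactone that is later opened to the aldehyde.
- Right half: ring A is bought as 4,4-dimethylcyclohexenone and ring B is formed on it by a cis-selective Diels–Alder reaction.

Assumption: (E,E)-homofarnesic acid, the L-fructose-derived Shi ketone and 4,4-dimethylcyclohex-2-enone are purchased; α is the decalin face carrying the two ring-fusion hydrogens, β the opposite face.

**Step 1**
Reactants: 1 (3E,7E)-homofarnesic acid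
Product: 2 methyl (3E,7E)-homofarnesoate
Conditions: MeI, K2CO3, DMF, 23 °C
Reagents that add atoms: iodomethane (CI)
Why: SN2 O-alkylation of the carboxylate without alkene isomerisation gives the ester, whose CH2CO2Me group deactivates the 3,4-alkene for step 2 and later terminates the cascade; no stereocentre is formed.

**Step 2**
Reactants: 2 methyl (3E,7E)-homofarnesoate
Product: 3 methyl (3E,7S,8S,11S)-7,8:11,12-diepoxy-4,8,12-trimethyltridec-3-enoate
Conditions: 1,2:4,5-di-O-isopropylidene-β-L-erythro-2,3-hexodiulo-2,6-pyranose (0.4 equiv), Oxone (2KHSO5·KHSO4·K2SO4), K2CO3, Bu4NHSO4, MeCN–CH2(OMe)2 / aq. Na2B4O7 (pH 10.5), 0 °C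
Reagents that add atoms: potassium peroxymonosulfate ([K+].[O-]S(=O)(=O)OO)
Why: Shi asymmetric epoxidation, in which the chiral dioxirane epoxidises the two remote electron-rich trisubstituted alkenes through the spiro transition state to the (7S,8S) and (11S) epoxides, while the 3,4-alkene next to the ester-bearing carbon reacts much more slowly (as in farnesyl acetate).

**Step 3**
Reactants: 3 diepoxy ester
Product: 4 silylated tricyclic lactone (oxepane / cyclohexane / trans γ-lactone)
Conditions: Et3SiOTf (1.2 equiv), 2,6-di-tert-butyl-4-methylpyridine, CH2Cl2, −78 °C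
Reagents that add atoms: triethylsilyl trifluoromethanesulfonate (CC[Si](CC)(CC)OS(=O)(=O)C(F)(F)F)
Why: Proposed new method: silyl activation of the terminal epoxide lets the 7,8-epoxide oxygen open it at the tertiary carbon (oxepane), the epoxonium is opened with inversion by the (E)-3,4-alkene through a chair transition state (5a-methyl axial, C6 chain equatorial), and the tertiary cation is captured anti by the ester carbonyl oxygen (equatorial C–O, methyl lost as MeOTf), so all five stereocentres follow from the epoxide centres and the alkene geometry; the closest known reactions are silyl-triflate-promoted tandem oxa-/carbacyclisations of polyepoxy alkenes and the lactonising cyclisation of homofarnesic acid to sclareolide.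

**Step 4**
Reactants: 4 silylated tricyclic lactone
Product: 5 lactol (anomer mixture)
Conditions: i-Bu2AlH (1.1 equiv), CH2Cl2, −78 °C; aq. KNaC4H4O6
Reagents that add atoms: none
Why: partial lactone reduction stops at the tetrahedral aluminate at −78 °C, and the new hemiacetal centre is an inconsequential anomer mixture.

**Step 5**
Reactants: 6 4,4-dimethylcyclohex-2-en-1-one; 7 isoprene
Product: 8 (4aR,8aS)-4,4,6-trimethyl-3,4,4a,5,8,8a-hexahydronaphthalen-1(2H)-one
Conditions: (S)-1-(2-methylphenyl)-3,3-diphenyltetrahydro-1H,3H-pyrrolo[1,2-c][1,3,2]oxazaborole (20 mol%), AlBr3 (16 mol%), isoprene (5 equiv), CH2Cl2, −40 → −20 °C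
Reagents that add atoms: none
Why: catalytic enantioselective Diels–Alder reaction (Corey oxazaborolidinium Lewis acid), in which suprafacial addition fixes the cis ring fusion, the "para" orientation puts the diene methyl on C6, and the chiral Lewis acid selects the enone face for (4aR,8aS); the sense is assigned by analogy with cyclohexenone adducts, and the mirror-image catalyst is used if it proves opposite.

**Step 6**
Reactants: 8 cis-octalone
Product: 9 (4aR,8aS)-4,4,6-trimethyl-1-methylidene-1,2,3,4,4a,5,8,8a-octahydronaphthalene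
Conditions: Ph3PCH3Br, KOt-Bu, THF, 0 → 23 °C (ylide pre-formed)
Reagents that add atoms: methyltriphenylphosphonium bromide (C[P+](c1ccccc1)(c1ccccc1)c1ccccc1.[Br-])
Why: Wittig methylenation of the ring A ketone, where the pre-formed ylide adds faster than it enolises so the cis fusion is kept.

**Step 7**
Reactants: 9 exocyclic alkene
Product: 10 (1S,4aR,8aS)-1,4,4,6-tetramethyl-1,2,3,4,4a,5,8,8a-octahydronaphthalen-1-ol
Conditions: Co(acac)2 (20 mol%), PhSiH3 (2 equiv), O2 (1 atm), THF, 23 °C; aq. Na2S2O3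
Reagents that add atoms: dioxygen (O=O)
Why: Mukaiyama hydration by hydrogen-atom transfer, in which H adds to the unhindered exocyclic CH2 faster than to the trisubstituted ring alkene and the tertiary C1 radical is oxygenated from the equatorial side because the axial face is blocked by the axial C5 methylene, giving equatorial α-OH and axial β-methyl (1S).

**Step 8**
Reactants: 10 tertiary alcohol
Product: 11 (1S,4aR,5R,8aS)-1,4,4,6-tetramethyl-1,2,3,4,4a,5,8,8a-octahydronaphthalene-1,5-diol
Conditions: SeO2 (0.5 equiv), t-BuOOH (3 equiv), CH2Cl2, 23 °C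
Reagents that add atoms: selenium dioxide (O=[Se]=O), re-oxidised by tert-butyl hydroperoxide (CC(C)(C)OO)
Why: Sharpless–Umbreit allylic oxidation (ene reaction then [2,3] shift), which by the Guillemonat rules oxidises the ring CH2 next to the more substituted alkene carbon (C5) from the less hindered α face; the new centre is removed in step 9.

**Step 9**
Reactants: 11 allylic diol
Product: 12 (4aS,5S,8aR)-5-hydroxy-2,5,8,8-tetramethyl-4a,5,6,7,8,8a-hexahydronaphthalen-1(4H)-one
Conditions: MnO2 (activated, 20 equiv), CH2Cl2, 23 °C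
Reagents that add atoms: none
Why: neutral MnO2 oxidises only the allylic secondary alcohol and does not epimerise the α-stereocentre C8a.

**Step 10**
Reactants: 5 lactol; 12 enone
Product: 14 tertiary allylic alcohol with both halves joined, via hydrazone 13 (not isolated)
Conditions: N2H4·H2O (1.2 equiv), THF, 23 °C; then 12, [Ru(p-cymene)Cl2]2 (2.5 mol%), Me2PCH2CH2PMe2 (5 mol%), K3PO4 (0.5 equiv), THF, 45 °C
Reagents that add atoms: none
Why: ruthenium-catalysed Wolff–Kishner-type carbonyl umpolung, in which the N–H hydrazone of the left-half aldehyde binds divalent ruthenium, its carbon adds 1,2 to the ketone through a six-membered transition state and N2 is lost, so two carbonyl carbons are joined and the former aldehyde carbon ends as CH2; the new carbinol centre (drawn for α-face attack) is erased in step 11.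

**Step 11**
Reactants: 14 tertiary allylic alcohol
Product: 15 tetrasubstituted enone
Conditions: C5H5NH[CrO3Cl] (3 equiv), NaOAc, 4 Å sieves, CH2Cl2, 0 → 23 °C
Reagents that add atoms: pyridinium chlorochromate ([O-][Cr](=O)(=O)Cl.c1cc[nH+]cc1)
Why: Dauben–Michno oxidative 1,3-transposition, in which the tertiary allylic chromate ester shifts [3,3] to the secondary ester and is oxidised to the enone; the left-half secondary alcohol is masked as its Et3Si ether and the other tertiary alcohols are inert.

**Step 12**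
Reactants: 15 tetrasubstituted enone
Product: 18 trisubstituted-alkene triol, via tosylhydrazone 16 (not isolated), via allylic diazene 17 (not isolated)
Conditions: TsNHNH2 (1.5 equiv), PPTS (0.2 equiv), MeOH, 40 °C; evaporate; catecholborane (6 equiv), CHCl3, 0 °C; NaOAc·3H2O, 60 °C
Reagents that add atoms: none
Why: Kabalka reductive 1,3-transposition of an enone tosylhydrazone, in which acidic methanol forms the hydrazone and removes the Et3Si ether, hydride adds axially to C=N from the convex α face, sulfinate loss gives the β allylic diazene, and its suprafacial retro-ene loss of N2 delivers hydrogen to the side-chain carbon on the β face (5R) while the alkene moves next to the methyl.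

**Step 13**
Reactants: 18 trisubstituted-alkene triol
Product: 19 target
Conditions: O2, visible light, tetraphenylporphyrin (1 mol%), CH2Cl2, −20 °C
Reagents that add atoms: dioxygen (O=O)
Why: Schenck ene reaction of singlet oxygen, in which the cis effect directs abstraction to the ring side of the trisubstituted alkene and suprafacial removal of the β C5–H (set in step 12) with C–O bonding at the alkene CH on the same β face gives the (R)-hydroperoxide and the tetrasubstituted alkene.

**Compound list**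
1 | (3E,7E)-4,8,12-trimethyltrideca-3,7,11-trienoic acid | OC(=O)C/C=C(\C)CC/C=C(\C)CCC=C(C)C | starting material
2 | methyl (3E,7E)-4,8,12-trimethyltrideca-3,7,11-trienoate | COC(=O)C/C=C(\C)CC/C=C(\C)CCC=C(C)C | intermediate
3 | methyl (3E,7S,8S,11S)-7,8:11,12-diepoxy-4,8,12-trimethyltridec-3-enoate | COC(=O)C/C=C(\C)CC[C@@H]1O[C@@]1(C)CC[C@@H]1OC1(C)C | intermediate
4 | 1,7-lactone of {(3S,5aS,6S,7S,9aS)-7-hydroxy-2,2,5a,7-tetramethyl-3-[(triethylsilyl)oxy]decahydro-1-benzoxepin-6-yl}acetic acid | O=C1C[C@H]2[C@]3(C)CC[C@H](O[Si](CC)(CC)CC)C(C)(C)O[C@H]3CC[C@]2(C)O1 | intermediate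
5 | lactol of 4 (cyclic hemiacetal of the 6-(2-oxoethyl) aldehyde with the 7-hydroxyl, anomer mixture) | OC1C[C@H]2[C@]3(C)CC[C@H](O[Si](CC)(CC)CC)C(C)(C)O[C@H]3CC[C@]2(C)O1 | intermediate
6 | 4,4-dimethylcyclohex-2-en-1-one | O=C1C=CC(C)(C)CC1 | starting material
7 | isoprene (2-methylbuta-1,3-diene) | C=CC(C)=C | starting material
8 | (4aR,8aS)-4,4,6-trimethyl-3,4,4a,5,8,8a-hexahydronaphthalen-1(2H)-one | CC1=CC[C@H]2[C@@H](C1)C(C)(C)CCC2=O | intermediate
9 | (4aR,8aS)-4,4,6-trimethyl-1-methylidene-1,2,3,4,4a,5,8,8a-octahydronaphthalene | CC1=CC[C@H]2[C@@H](C1)C(C)(C)CCC2=C | intermediate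
10 | (1S,4aR,8aS)-1,4,4,6-tetramethyl-1,2,3,4,4a,5,8,8a-octahydronaphthalen-1-ol | CC1=CC[C@H]2[C@@H](C1)C(C)(C)CC[C@]2(C)O | intermediate
11 | (1S,4aR,5R,8aS)-1,4,4,6-tetramethyl-1,2,3,4,4a,5,8,8a-octahydronaphthalene-1,5-diol | CC1=CC[C@H]2[C@@H]([C@H]1O)C(C)(C)CC[C@]2(C)O | intermediate
12 | (4aS,5S,8aR)-5-hydroxy-2,5,8,8-tetramethyl-4a,5,6,7,8,8a-hexahydronaphthalen-1(4H)-one | CC1=CC[C@H]2[C@@H](C1=O)C(C)(C)CC[C@]2(C)O | intermediate
13 | {(3S,5aS,6S,7S,9aS)-7-hydroxy-2,2,5a,7-tetramethyl-3-[(triethylsilyl)oxy]decahydro-1-benzoxepin-6-yl}acetaldehyde hydrazone | NN=CC[C@H]1[C@]2(C)CC[C@H](O[Si](CC)(CC)CC)C(C)(C)O[C@H]2CC[C@]1(C)O | intermediate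
14 | (1S,4aS,5S,8aR)-1-{2-[(3S,5aS,6S,7S,9aS)-7-hydroxy-2,2,5a,7-tetramethyl-3-[(triethylsilyl)oxy]decahydro-1-benzoxepin-6-yl]ethyl}-2,5,8,8-tetramethyl-1,4,4a,5,6,7,8,8a-octahydronaphthalene-1,5-diol | CC1=CC[C@H]2[C@@H]([C@@]1(O)CC[C@H]1[C@]3(C)CC[C@H](O[Si](CC)(CC)CC)C(C)(C)O[C@H]3CC[C@]1(C)O)C(C)(C)CC[C@]2(C)O | intermediate
15 | (4aR,8S,8aS)-8-hydroxy-4-{2-[(3S,5aS,6S,7S,9aS)-7-hydroxy-2,2,5a,7-tetramethyl-3-[(triethylsilyl)oxy]decahydro-1-benzoxepin-6-yl]ethyl}-3,5,5,8-tetramethyl-4a,5,6,7,8,8a-hexahydronaphthalen-2(1H)-one | CC1=C(CC[C@H]2[C@]3(C)CC[C@H](O[Si](CC)(CC)CC)C(C)(C)O[C@H]3CC[C@]2(C)O)[C@@H]2[C@H](CC1=O)[C@@](C)(O)CCC2(C)C | intermediate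
16 | N′-[(4aR,8S,8aS)-4-{2-[(3S,5aS,6S,7S,9aS)-3,7-dihydroxy-2,2,5a,7-tetramethyldecahydro-1-benzoxepin-6-yl]ethyl}-8-hydroxy-3,5,5,8-tetramethyl-4a,5,6,7,8,8a-hexahydronaphthalen-2(1H)-ylidene]-4-methylbenzenesulfonohydrazide | CC1=C(CC[C@H]2[C@]3(C)CC[C@H](O)C(C)(C)O[C@H]3CC[C@]2(C)O)[C@@H]2[C@H](CC1=NNS(=O)(=O)c1ccc(C)cc1)[C@@](C)(O)CCC2(C)C | intermediate
17 | (3S,5aS,6S,7S,9aS)-6-{2-[(3R,4aS,5S,8aR)-3-diazenyl-5-hydroxy-2,5,8,8-tetramethyl-3,4,4a,5,6,7,8,8a-octahydronaphthalen-1-yl]ethyl}-2,2,5a,7-tetramethyldecahydro-1-benzoxepine-3,7-diol | CC1=C(CC[C@H]2[C@]3(C)CC[C@H](O)C(C)(C)O[C@H]3CC[C@]2(C)O)[C@@H]2[C@H](C[C@H]1N=N)[C@@](C)(O)CCC2(C)C | intermediate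
18 | (3S,5aS,6S,7S,9aS)-6-{2-[(1R,4aS,5S,8aR)-5-hydroxy-2,5,8,8-tetramethyl-1,4,4a,5,6,7,8,8a-octahydronaphthalen-1-yl]ethyl}-2,2,5a,7-tetramethyldecahydro-1-benzoxepine-3,7-diol; in the ring numbering of 10 the decalin is (1S,4aR,5R,8aS) with the chain on C5 | CC1=CC[C@H]2[C@@H]([C@H]1CC[C@H]1[C@]3(C)CC[C@H](O)C(C)(C)O[C@H]3CC[C@]1(C)O)C(C)(C)CC[C@]2(C)O | intermediate
19 | (3S,5aS,6S,7S,9aS)-6-{2-[(3R,4aS,5S,8aR)-3-hydroperoxy-5-hydroxy-2,5,8,8-tetramethyl-3,4,4a,5,6,7,8,8a-octahydronaphthalen-1-yl]ethyl}-2,2,5a,7-tetramethyldecahydro-1-benzoxepine-3,7-diol | CC1=C(CC[C@H]2[C@]3(C)CC[C@H](O)C(C)(C)O[C@H]3CC[C@]2(C)O)[C@@H]2[C@H](C[C@H]1OO)[C@@](C)(O)CCC2(C)C | target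

**Step count**
Total steps: 13. Longest linear sequence: 9 (steps 5 to 13).

**Three steps most likely to fail**

Step 3 (cascade). The ester carbonyl may not capture the tertiary cation, so that proton loss or an interrupted cascade wins.

Step 10 (union). The ketone 12 is hindered and enolisable, and the ruthenium-bound carbanion could add 1,4 or epimerise C8a. The fallback keeps the reversed-polarity logic but uses a stoichiometric acyl anion, setting out from 5. Propane-1,3-dithiol and BF3·OEt2 at −40 °C give the 1,3-dithiane F1. Double deprotonation with n-BuLi in THF at −30 °C and addition to the lithium alkoxide of 12 at −78 °C gives the dithiane carbinol F2. Raney Ni in EtOH removes the sulfur and returns to the route at 14.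

Step 13 (ene reaction). Singlet oxygen may abstract the ring CH2 hydrogen or a methyl hydrogen instead, and the C5–H must be pseudoaxial.

**Further compounds**
F1 | step 10 | 2-({(3S,5aS,6S,7S,9aS)-7-hydroxy-2,2,5a,7-tetramethyl-3-[(triethylsilyl)oxy]decahydro-1-benzoxepin-6-yl}methyl)-1,3-dithiane | C1CSC(SC1)C[C@H]1[C@]2(C)CC[C@H](O[Si](CC)(CC)CC)C(C)(C)O[C@H]2CC[C@]1(C)O
F2 | step 10 | (4aS,5S,8aR)-1-[2-({(3S,5aS,6S,7S,9aS)-7-hydroxy-2,2,5a,7-tetramethyl-3-[(triethylsilyl)oxy]decahydro-1-benzoxepin-6-yl}methyl)-1,3-dithian-2-yl]-2,5,8,8-tetramethyl-1,4,4a,5,6,7,8,8a-octahydronaphthalene-1,5-diol (C1 hydroxyl β) | CC1=CC[C@H]2[C@@H]([C@@]1(O)C1(SCCCS1)C[C@H]1[C@]3(C)CC[C@H](O[Si](CC)(CC)CC)C(C)(C)O[C@H]3CC[C@]1(C)O)C(C)(C)CC[C@]2(C)O
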